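**Strategy.** The route rests on one disconnection in ring A (C1–C2–C3–C4–C5–C9) of the bicyclo[3.3.1]nonane core. C4 is a carbonyl carbon with no other substituent, flanked by the alkene carbon C3 and the fully substituted bridgehead C5, so it can enter as carbon monoxide. In one operation a palladium-mediated carbonylation couples a C3 vinyl iodide with the C5 enolate of the ring-B ketone (C9), forming C3–C4 and C4–C5, closing ring A and fixing C5. The precursor is a 4,6-digeranyl-3,3-dimethylcyclohexanone whose quaternary C1 carries prenyl and a 2-iodo-3-methoxy-3-arylacryloyl chain (aroyl masked as methyl enol ether, catechol as TIPS ethers). C7 and C1 are set earlier by auxiliary alkylation and anti prenylation.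

Key step: step 14

Conventions: geranyl = (2E)-3,7-dimethylocta-2,6-dien-1-yl; prenyl = 3-methylbut-2-en-1-yl; TIPS = triisopropylsilyl. In cyclohexanones 10–22, ring carbons 1, 2, 3, 4, 5 and 6 become C9, C1, C8, C7, C6 and C5 of the bicyclic core.

Assumption: the (S)-benzyl auxiliary is taken to direct geranyl bromide to the azaenolate face that gives the (R)-centre drawn in 6 and 7; should the opposite sense be found, the enantiomeric auxiliary is used and nothing else changes.

Step 1
Reactants: 1 (S)-4-benzyloxazolidin-2-one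
Product: 2 (S)-3-amino-4-benzyloxazolidin-2-one
Conditions: NaH, dioxane, rt; then O-(4-nitrobenzoyl)hydroxylamine, rt
Reagents that add atoms: O-(4-nitrobenzoyl)hydroxylamine, NOC(=O)c1ccc(cc1)[N+](=O)[O-]
Why: Electrophilic N-amination of the sodium salt of the cyclic carbamate by the O-acylhydroxylamine should give the N-amino auxiliary without touching its stereocentre.

Step 2
Reactants: 2 (S)-3-amino-4-benzyloxazolidin-2-one; 3 3-ethoxycyclohex-2-en-1-one
Product: 4 (S)-4-benzyl-3-[(3-ethoxycyclohex-2-en-1-ylidene)amino]oxazolidin-2-one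
Conditions: p-TsOH·H2O (cat.), CH2Cl2, 4 Å MS, reflux
Reagents that add atoms: none
Why: Acid-catalysed hydrazone condensation with removal of water should take place at the carbonyl carbon of the vinylogous ester, the weakly nucleophilic N-amino carbamate adding 1,2 so that the enol ether is kept.

Step 3
Reactants: 4 hydrazone of 3-ethoxycyclohexenone; 5 geranyl bromide
Product: 6 (S)-4-benzyl-3-{[(6R)-3-ethoxy-6-geranylcyclohex-2-en-1-ylidene]amino}oxazolidin-2-one
Conditions: LDA, THF, −78 °C; then 5, −78 → −40 °C
Reagents that add atoms: none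
Why: Azaenolate alkylation of a chiral N-amino cyclic carbamate hydrazone: LDA removes a proton from the only sp3 α-carbon (C6), and the carbamate-chelated azaenolate should be alkylated by the allylic bromide (SN2) on the face away from the benzyl group, which sets the geranyl-bearing centre (the future C7).

Step 4
Reactants: 6 geranylated hydrazone
Product: 7 (R)-3-ethoxy-6-geranylcyclohex-2-en-1-one
Conditions: p-TsOH·H2O, acetone/H2O, 0 °C → rt
Reagents that add atoms: water, O
Why: Acid-catalysed hydrazone hydrolysis with transfer of the auxiliary to acetone should free the ketone under conditions mild enough to keep the α-stereocentre and the enol ether.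

Step 5
Reactants: 7 (R)-3-ethoxy-6-geranylcyclohex-2-en-1-one
Product: 9 (R)-4-geranyl-3-methylcyclohex-2-en-1-one, via lithium alkoxide 8 (not isolated)
Conditions: MeLi, CeCl3, THF, −78 °C; then 1 M HCl, 0 °C
Reagents that add atoms: methyllithium, [Li]C; water, O
Why: Stork–Danheiser transposition: cerium-assisted 1,2-addition of methyllithium (which avoids enolisation of the α-stereocentre) followed by acid hydrolysis of the enol ether and loss of water should give the transposed 3-methyl enone, in which the stereocentre has become the untouched γ-carbon.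

Step 6
Reactants: 9 (R)-4-geranyl-3-methylcyclohex-2-en-1-one; 5 geranyl bromide
Product: 10 4,6-digeranyl-3-methylcyclohex-2-en-1-one (C4 as in 9; C6 epimers)
Conditions: LDA, THF, −78 °C; then 5, DMPU, −78 → −30 °C
Reagents that add atoms: none
Why: Kinetic α′-deprotonation of the enone and SN2 alkylation of the cross-conjugated enolate should install the second geranyl group, the new centre (future C5) being left uncontrolled on purpose because step 14 planarises it, while the γ-centre is not deprotonated under kinetic control.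

Step 7
Reactants: 10 4,6-digeranyl-3-methylcyclohex-2-en-1-one
Product: 12 4,6-digeranyl-2-(1-hydroxyethyl)-3,3-dimethylcyclohexan-1-one (diastereomer mixture), via lithium enolate 11 (not isolated)
Conditions: Me2CuLi, Et2O, −78 → −10 °C; then MeCHO, −78 °C; aq. NH4Cl
Reagents that add atoms: lithium dimethylcuprate, [Li+].C[Cu-]C; acetaldehyde, CC=O
Why: Tandem Gilman conjugate addition–aldol reaction: the cuprate adds the second methyl group to the β-carbon (no stereocentre results at the CMe2 carbon) and the regiodefined enolate should add to acetaldehyde at ring carbon 2, the new centres there and at the carbinol being irrelevant because both are erased in steps 8 and 9.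

Step 8
Reactants: 12 aldol adduct
Product: 13 2-acetyl-4,6-digeranyl-3,3-dimethylcyclohexan-1-one
Conditions: Dess–Martin periodinane, NaHCO3, CH2Cl2, 0 °C → rt
Reagents that add atoms: none
Why: Dess–Martin oxidation of the secondary alcohol should give the enolisable 2-acetyl ketone under buffered, non-acidic conditions that leave the four trisubstituted alkenes alone.

Step 9
Reactants: 13 2-acetyl-4,6-digeranyl-3,3-dimethylcyclohexan-1-one; 14 prenyl bromide
Product: 15 2-acetyl-4,6-digeranyl-3,3-dimethyl-2-prenylcyclohexan-1-one (prenyl trans to the C4 geranyl group)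
Conditions: NaH, THF, 0 °C; then Pd(PPh3)4 (5 mol %), 14, rt
Reagents that add atoms: none
Why: Tsuji–Trost allylic alkylation of the stabilised diketone enolate: the π-prenylpalladium should be attacked at its unsubstituted terminus, C-alkylation being the thermodynamic outcome because any O-prenyl ether re-ionises, and chair-like axial attack places prenyl syn to the axial hydrogen on ring carbon 4, that is trans to the equatorial geranyl group, which sets the quaternary centre (future C1) with acetyl cis to that chain.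

Step 10
Reactants: 16 methyl 3,4-dihydroxybenzoate
Product: 17 methyl 3,4-bis(triisopropylsilyloxy)benzoate
Conditions: TIPSCl, imidazole, DMF, rt
Reagents that add atoms: triisopropylsilyl chloride, CC(C)[Si](Cl)(C(C)C)C(C)C
Why: Silylation of both phenols with a silyl chloride and imidazole should proceed without affecting the ester.

Step 11
Reactants: 15 prenylated acetyl ketone; 17 methyl 3,4-bis(triisopropylsilyloxy)benzoate
Product: 18 2-{3-[3,4-bis(triisopropylsilyloxy)phenyl]-3-oxopropanoyl}-4,6-digeranyl-3,3-dimethyl-2-prenylcyclohexan-1-one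
Conditions: LiHMDS (2.2 equiv), THF, −78 → 0 °C; then 17, 0 °C → rt
Reagents that add atoms: none
Why: Crossed Claisen condensation: the base should deprotonate the unhindered acetyl methyl group in preference to the tertiary hydrogen on ring carbon 6, and the enolate is acylated on carbon by the non-enolisable aryl ester, the diketonate being the thermodynamic sink.

Step 12
Reactants: 18 aryl 1,3-diketone
Product: 19 2-{(2Z)-3-[3,4-bis(triisopropylsilyloxy)phenyl]-3-methoxyprop-2-enoyl}-4,6-digeranyl-3,3-dimethyl-2-prenylcyclohexan-1-one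
Conditions: TMSCHN2, MeOH/toluene (1:4), 0 °C
Reagents that add atoms: (trimethylsilyl)diazomethane, C[Si](C)(C)C=[N+]=[N-]
Why: O-methylation of the enolised 1,3-diketone with a diazoalkane, which does not C-alkylate, should occur on the aryl-side oxygen because the other oxygen is buried under the quaternary ring carbon with its prenyl and gem-dimethyl neighbours.

Step 13
Reactants: 19 methyl enol ether
Product: 20 2-{(2Z)-3-[3,4-bis(triisopropylsilyloxy)phenyl]-2-iodo-3-methoxyprop-2-enoyl}-4,6-digeranyl-3,3-dimethyl-2-prenylcyclohexan-1-one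
Conditions: NIS, CH2Cl2, 0 °C, dark
Reagents that add atoms: N-iodosuccinimide, O=C1CCC(=O)N1I
Why: Electrophilic α-iodination of the vinylogous ester (attack of the iodonium source on the enol ether carbon, then loss of the proton) should be chemoselective because the aryl- and methoxy-stabilised cation forms far more easily than an iodonium ion on an isolated trisubstituted alkene, and either alkene geometry of the product serves.

Step 14
Reactants: 20 vinyl iodide ketone
Product: 23 3-{[3,4-bis(triisopropylsilyloxy)phenyl](methoxy)methylidene}-5,7-digeranyl-8,8-dimethyl-1-prenylbicyclo[3.3.1]nonane-2,4,9-trione (configuration of the target), via lithium enolate 21 (not isolated), via zinc enolate 22 (not isolated)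
Conditions: LDA (1.05 equiv), THF, −78 → −40 °C; ZnCl2 (1.2 equiv), −40 → 0 °C; then Pd2(dba)3 (10 mol %), Xantphos (20 mol %), CO (1 atm), 25 → 50 °C
Reagents that add atoms: carbon monoxide, [C-]#[O+]
Why: Proposed new method: LDA removes the only α-proton of the C9 ketone (C5–H, C1 being quaternary) and ZnCl2 turns the enolate into its zinc enolate; Pd(0) then inserts into the C3–I bond, CO inserts to give the C4 acyl-palladium, and transmetalation of the tethered zinc enolate followed by C–C reductive elimination forms C4–C5 after C3–C4. The closest known reactions are the intermolecular palladium-catalysed carbonylative α-arylation of ketone enolates to 1,3-diketones, the carbonylative Negishi coupling, and the intramolecular palladium-catalysed α-alkenylation of ketones by vinyl iodides that closes bridged bicyclo[3.3.1]nonanones; the intramolecular, bridged, quaternary-centre-forming carbonylative case has not been shown. Ring A (C1–C2–C3–C4–C5–C9) closes in a 6-(enolendo)-exo-trig mode, C5 attacking the exocyclic acyl carbon. The new quaternary stereocentre C5 is dictated by the tether: the acyl chain sits on C1 and can reach only the enolate face cis to C2, and the planar enolate makes both C5 epimers of 20 converge. The step needs C-acylation in preference to O-acylation (which would give an unstrained six-membered enol lactone O–C9–C1–C2–C3–C4 and is the serious competitor), CO insertion ahead of 5-exo carbopalladation of the C1 prenyl alkene by the vinyl-palladium (or 6-exo by the acyl-palladium), and capture by palladium ahead of enolate addition–elimination at the methoxy-bearing carbon. The covalent, weakly basic zinc enolate and the wide-bite-angle ligand are chosen to favour the carbon-bound palladium enolate and fast reductive elimination, the CO atmosphere and the low insertion aptitude of trisubstituted alkenes disfavour the Heck pathways, and the tetrasubstituted, methoxy-donated β-carbon is a poor acceptor.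

Step 15
Reactants: 23 bicyclic trione methyl enol ether
Product: 24 oblongifolin D 3′,4′-bis(triisopropylsilyl) ether
Conditions: LiCl, DMSO, 100 °C; then aq. NH4Cl
Reagents that add atoms: none
Why: Krapcho-type nucleophilic demethylation (SN2 of chloride at the O-methyl carbon of the doubly activated vinylogous ester) should release the triketone as its enolate, while aryl silyl ethers and alkenes are inert to chloride.

Step 16
Reactants: 24 bis-silyl ether
Product: 25 oblongifolin D
Conditions: TBAF, AcOH, THF, 0 °C
Reagents that add atoms: none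
Why: Fluoride cleavage of the two aryl silyl ethers, buffered with acetic acid so that catecholate and triketone enolate are not exposed to strong base, should give the target, in which no stereocentre is epimerisable.

**Compound list**

1 | (S)-4-benzyloxazolidin-2-one | O=C1N[C@@H](Cc2ccccc2)CO1 | starting material
2 | (S)-3-amino-4-benzyloxazolidin-2-one | NN1[C@@H](Cc2ccccc2)COC1=O | intermediate
3 | 3-ethoxycyclohex-2-en-1-one | CCOC1=CC(=O)CCC1 | starting material
4 | (S)-4-benzyl-3-[(3-ethoxycyclohex-2-en-1-ylidene)amino]oxazolidin-2-one (C=N geometry not assigned) | CCOC1=CC(CCC1)=NN2[C@@H](Cc3ccccc3)COC2=O | intermediate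
5 | geranyl bromide, (2E)-1-bromo-3,7-dimethylocta-2,6-diene | CC(C)=CCC/C(C)=C/CBr | starting material
6 | (S)-4-benzyl-3-{[(6R)-3-ethoxy-6-geranylcyclohex-2-en-1-ylidene]amino}oxazolidin-2-one | CC(C)=CCC/C(C)=C/C[C@H]1CCC(OCC)=CC1=NN2[C@@H](Cc3ccccc3)COC2=O | intermediate
7 | (R)-3-ethoxy-6-geranylcyclohex-2-en-1-one | CC(C)=CCC/C(C)=C/C[C@H]1CCC(OCC)=CC1=O | intermediate
8 | lithium (6R)-3-ethoxy-6-geranyl-1-methylcyclohex-2-en-1-olate (C1 epimers) | CC(C)=CCC/C(C)=C/C[C@H]1CCC(OCC)=CC1(C)O[Li] | intermediate
9 | (R)-4-geranyl-3-methylcyclohex-2-en-1-one | CC(C)=CCC/C(C)=C/C[C@H]1CCC(=O)C=C1C | intermediate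
10 | 4,6-digeranyl-3-methylcyclohex-2-en-1-one (geranyl-bearing C4 unchanged from 9; C6 epimers) | CC(C)=CCC/C(C)=C/C[C@H]1CC(C/C=C(\C)CCC=C(C)C)C(=O)C=C1C | intermediate
11 | lithium 4,6-digeranyl-3,3-dimethylcyclohex-1-en-1-olate (C4 as in 9; C6 epimers) | CC(C)=CCC/C(C)=C/C[C@H]1CC(C/C=C(\C)CCC=C(C)C)C(O[Li])=CC1(C)C | intermediate
12 | 4,6-digeranyl-2-(1-hydroxyethyl)-3,3-dimethylcyclohexan-1-one (C4 as in 9; C2, C6 and carbinol carbon as mixtures) | CC(C)=CCC/C(C)=C/C[C@H]1CC(C/C=C(\C)CCC=C(C)C)C(=O)C(C(C)O)C1(C)C | intermediate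
13 | 2-acetyl-4,6-digeranyl-3,3-dimethylcyclohexan-1-one (enolisable at C2; C4 as in 9; C6 epimers) | CC(C)=CCC/C(C)=C/C[C@H]1CC(C/C=C(\C)CCC=C(C)C)C(=O)C(C(C)=O)C1(C)C | intermediate
14 | prenyl bromide, 1-bromo-3-methylbut-2-ene | CC(C)=CCBr | starting material
15 | 2-acetyl-4,6-digeranyl-3,3-dimethyl-2-prenylcyclohexan-1-one (prenyl on C2 trans, acetyl cis, to geranyl on C4; C4 as in 9; C6 epimers) | CC(C)=CCC/C(C)=C/C[C@H]1CC(C/C=C(\C)CCC=C(C)C)C(=O)[C@@](CC=C(C)C)(C(C)=O)C1(C)C | intermediate
16 | methyl 3,4-dihydroxybenzoate | COC(=O)c1ccc(O)c(O)c1 | starting material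
17 | methyl 3,4-bis(triisopropylsilyloxy)benzoate | COC(=O)c1ccc(O[Si](C(C)C)(C(C)C)C(C)C)c(O[Si](C(C)C)(C(C)C)C(C)C)c1 | intermediate
18 | 2-{3-[3,4-bis(triisopropylsilyloxy)phenyl]-3-oxopropanoyl}-4,6-digeranyl-3,3-dimethyl-2-prenylcyclohexan-1-one (enolised diketone; ring stereochemistry as in 15) | CC(C)=CCC/C(C)=C/C[C@H]1CC(C/C=C(\C)CCC=C(C)C)C(=O)[C@@](CC=C(C)C)(C(=O)CC(=O)c2ccc(O[Si](C(C)C)(C(C)C)C(C)C)c(O[Si](C(C)C)(C(C)C)C(C)C)c2)C1(C)C | intermediate
19 | 2-{(2Z)-3-[3,4-bis(triisopropylsilyloxy)phenyl]-3-methoxyprop-2-enoyl}-4,6-digeranyl-3,3-dimethyl-2-prenylcyclohexan-1-one (ring stereochemistry as in 15) | CC(C)=CCC/C(C)=C/C[C@H]1CC(C/C=C(\C)CCC=C(C)C)C(=O)[C@@](CC=C(C)C)(C(=O)/C=C(\OC)c2ccc(O[Si](C(C)C)(C(C)C)C(C)C)c(O[Si](C(C)C)(C(C)C)C(C)C)c2)C1(C)C | intermediate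
20 | 2-{(2Z)-3-[3,4-bis(triisopropylsilyloxy)phenyl]-2-iodo-3-methoxyprop-2-enoyl}-4,6-digeranyl-3,3-dimethyl-2-prenylcyclohexan-1-one (iodine and methoxy cis as drawn, the geometric isomer serves equally; ring stereochemistry as in 15) | CC(C)=CCC/C(C)=C/C[C@H]1CC(C/C=C(\C)CCC=C(C)C)C(=O)[C@@](CC=C(C)C)(C(=O)/C(I)=C(/OC)c2ccc(O[Si](C(C)C)(C(C)C)C(C)C)c(O[Si](C(C)C)(C(C)C)C(C)C)c2)C1(C)C | intermediate
21 | lithium enolate of 20 (enolate C1=C6 of the cyclohexanone, i.e. C9=C5 of the core) | CC(C)=CCC/C(C)=C/C[C@H]1CC(C/C=C(\C)CCC=C(C)C)=C(O[Li])[C@@](CC=C(C)C)(C(=O)/C(I)=C(/OC)c2ccc(O[Si](C(C)C)(C(C)C)C(C)C)c(O[Si](C(C)C)(C(C)C)C(C)C)c2)C1(C)C | intermediate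
22 | chlorozinc enolate of 20 (same enolate position as 21) | CC(C)=CCC/C(C)=C/C[C@H]1CC(C/C=C(\C)CCC=C(C)C)=C(O[Zn]Cl)[C@@](CC=C(C)C)(C(=O)/C(I)=C(/OC)c2ccc(O[Si](C(C)C)(C(C)C)C(C)C)c(O[Si](C(C)C)(C(C)C)C(C)C)c2)C1(C)C | intermediate
23 | 3-{[3,4-bis(triisopropylsilyloxy)phenyl](methoxy)methylidene}-5,7-digeranyl-8,8-dimethyl-1-prenylbicyclo[3.3.1]nonane-2,4,9-trione (C1, C5, C7 as in the target: geranyl on C7 cis to the C2–C3–C4 bridge, prenyl on C1 trans to it; methoxy drawn anti to C2) | CC(C)=CCC/C(C)=C/C[C@H]1C[C@]2(C/C=C(\C)CCC=C(C)C)C(=O)[C@@](CC=C(C)C)(C(=O)/C(=C(/OC)c3ccc(O[Si](C(C)C)(C(C)C)C(C)C)c(O[Si](C(C)C)(C(C)C)C(C)C)c3)C2=O)C1(C)C | intermediate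
24 | oblongifolin D 3′,4′-bis(triisopropylsilyl) ether: 3-[3,4-bis(triisopropylsilyloxy)benzoyl]-5,7-digeranyl-4-hydroxy-8,8-dimethyl-1-prenylbicyclo[3.3.1]non-3-ene-2,9-dione (stereocentres as in 23) | CC(C)=CCC/C(C)=C/C[C@H]1C[C@]2(C/C=C(\C)CCC=C(C)C)C(=O)[C@@](CC=C(C)C)(C(=O)C(C(=O)c3ccc(O[Si](C(C)C)(C(C)C)C(C)C)c(O[Si](C(C)C)(C(C)C)C(C)C)c3)=C2O)C1(C)C | intermediate
25 | oblongifolin D: 3-(3,4-dihydroxybenzoyl)-5,7-digeranyl-4-hydroxy-8,8-dimethyl-1-prenylbicyclo[3.3.1]non-3-ene-2,9-dione | CC(C)=CCC/C(C)=C/C[C@H]1C[C@]2(C/C=C(\C)CCC=C(C)C)C(=O)[C@@](CC=C(C)C)(C(=O)C(C(=O)c3ccc(O)c(O)c3)=C2O)C1(C)C | target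

**Step count.** Total: 16 steps. Longest linear sequence: 15 steps (1 → 25 through steps 1–9 and 11–16; step 10 is a one-step branch).

**Steps most likely to fail**

Step 14 (Proposed new method). The palladium-bound acyl group may be captured by the enolate oxygen instead of C5, closing the six-membered enol lactone. The enolate may also be consumed by addition–elimination at the methoxy-bearing carbon, or the organopalladium by alkene insertion, before the carbonylative coupling. The fallback uses known chemistry and sets out from 20. Palladium-catalysed reductive carbonylation (Pd(PPh3)4, CO, Bu3SnH, THF, 50 °C) should convert the C3–I bond into an aldehyde, giving the C3-formyl enone F1. An intramolecular aldol addition of the C5 enolate to this aldehyde (KHMDS, THF, −78 °C) should then give the bicyclic C4 carbinol F2; here attack through oxygen is reversible and only C-attack is productive. Dess–Martin oxidation of the carbinol returns to the route at 23.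

Step 9. The enolate may be alkylated on oxygen or at the tertiary terminus of the prenyl unit, or may fail to build the quaternary centre next to the gem-dimethyl carbon with useful facial selectivity. The fallback sets out from 13. Tsuji–Trost allylation with allyl acetate (NaH, Pd(PPh3)4, THF) uses a smaller electrophile that has no regiochemical issue and should give the C2-allyl diketone F3. Cross-metathesis with 2-methyl-2-butene (Hoveyda–Grubbs second-generation catalyst, 40 °C) then converts allyl into prenyl and returns to 15. The isopropylidene ends of the geranyl groups exchange degenerately, and the internal trisubstituted alkenes are expected to react much more slowly than the terminal one.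

Step 12. The enol may be methylated on the wrong oxygen (poor regioselectivity between the aryl-side and ring-side oxygens). The fallback sets out from 18 and uses the other regioisomer instead of discarding it. The ring-side methyl enol ether F4, with free aroyl ketone and methoxy cis to the aroyl group as delivered from the chelated enol, is iodinated with NIS to the vinyl iodide F5, in which iodine is cis to the ring carbon. F5 is also a C3 vinyl iodide, so carbonylative closure under the conditions of step 14 should give the endocyclic C2 methyl enol ether F6. Demethylation with LiCl in DMSO returns to the route at 24.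

**Further compounds**

F1 | step 14 | 2-{3-[3,4-bis(triisopropylsilyloxy)phenyl]-2-formyl-3-methoxyprop-2-enoyl}-4,6-digeranyl-3,3-dimethyl-2-prenylcyclohexan-1-one (ring stereochemistry as in 20; alkene geometry as drawn, inconsequential) | CC(C)=CCC/C(C)=C/C[C@H]1CC(C/C=C(\C)CCC=C(C)C)C(=O)[C@@](CC=C(C)C)(C(=O)/C(C=O)=C(/OC)c2ccc(O[Si](C(C)C)(C(C)C)C(C)C)c(O[Si](C(C)C)(C(C)C)C(C)C)c2)C1(C)C
F2 | step 14 | 3-{[3,4-bis(triisopropylsilyloxy)phenyl](methoxy)methylidene}-5,7-digeranyl-4-hydroxy-8,8-dimethyl-1-prenylbicyclo[3.3.1]nonane-2,9-dione (C4 carbinol epimers; C1, C5, C7 as in 23) | CC(C)=CCC/C(C)=C/C[C@H]1C[C@]2(C/C=C(\C)CCC=C(C)C)C(=O)[C@@](CC=C(C)C)(C(=O)/C(=C(/OC)c3ccc(O[Si](C(C)C)(C(C)C)C(C)C)c(O[Si](C(C)C)(C(C)C)C(C)C)c3)C2O)C1(C)C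
F3 | step 9 | 2-acetyl-2-allyl-4,6-digeranyl-3,3-dimethylcyclohexan-1-one (allyl trans to the C4 geranyl group; C6 epimers) | CC(C)=CCC/C(C)=C/C[C@H]1CC(C/C=C(\C)CCC=C(C)C)C(=O)[C@@](CC=C)(C(C)=O)C1(C)C
F4 | step 12 | 2-{(1Z)-3-[3,4-bis(triisopropylsilyloxy)phenyl]-1-methoxy-3-oxoprop-1-en-1-yl}-4,6-digeranyl-3,3-dimethyl-2-prenylcyclohexan-1-one (ring stereochemistry as in 15) | CC(C)=CCC/C(C)=C/C[C@H]1CC(C/C=C(\C)CCC=C(C)C)C(=O)[C@@](CC=C(C)C)(/C(OC)=C/C(=O)c2ccc(O[Si](C(C)C)(C(C)C)C(C)C)c(O[Si](C(C)C)(C(C)C)C(C)C)c2)C1(C)C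
F5 | step 12 | 2-{(1E)-3-[3,4-bis(triisopropylsilyloxy)phenyl]-2-iodo-1-methoxy-3-oxoprop-1-en-1-yl}-4,6-digeranyl-3,3-dimethyl-2-prenylcyclohexan-1-one (iodine cis to the ring carbon) | CC(C)=CCC/C(C)=C/C[C@H]1CC(C/C=C(\C)CCC=C(C)C)C(=O)[C@@](CC=C(C)C)(/C(OC)=C(/C(=O)c2ccc(O[Si](C(C)C)(C(C)C)C(C)C)c(O[Si](C(C)C)(C(C)C)C(C)C)c2)I)C1(C)C
F6 | step 12 | 3-[3,4-bis(triisopropylsilyloxy)benzoyl]-5,7-digeranyl-2-methoxy-8,8-dimethyl-1-prenylbicyclo[3.3.1]non-2-ene-4,9-dione (C1, C5, C7 as in 23) | CC(C)=CCC/C(C)=C/C[C@H]1C[C@]2(C/C=C(\C)CCC=C(C)C)C(=O)[C@@](CC=C(C)C)(C(OC)=C(C(=O)c3ccc(O[Si](C(C)C)(C(C)C)C(C)C)c(O[Si](C(C)C)(C(C)C)C(C)C)c3)C2=O)C1(C)C
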